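**Assumption:** the target is taken exactly as the SMILES draws it: germacrane numbering, (2S,6R,7S,8S,9S), C6–O/C12 lactone, C14 = CO2Me carbon on C10, C15 = CH2OH on C4, both ring alkenes cis within the ring (each E by CIP).

## Retrosynthetic overview

1. The ten-membered ring is formed last, by ring-closing metathesis at C1=C10 of the seco-lactone 26.
2. The γ-lactone ring and the C6–C7 bond are formed before it, by allylboration/lactonisation of west lactol 24 (C1–C6, C15) with east (Z)-allylboronate 13 (C7–C14).
3. East: organocatalytic α-isobutyryloxylation (C8), β-isocupreidine Morita–Baylis–Hillman reaction (C9–C10), bromo-olefination and Negishi borylmethylation (C11–C13).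
4. West: hydrogen-bond-catalysed hetero-Diels–Alder reaction (C2), then 1,2-addition/allylic transposition that fixes the C4=C5 geometry inside a six-membered lactol.
5. No protecting group is carried past the fragment stage; the metathesis delivers the target directly.

## Route

Step 1
Reactants: 1 3-[(tert-butyldimethylsilyl)oxy]propanal; 2 bis(2-methylpropanoyl) peroxide
Product: 3 (2S)-1-[(tert-butyldimethylsilyl)oxy]-3-oxopropan-2-yl 2-methylpropanoate
Conditions: (S)-2-(triphenylmethyl)pyrrolidine (10 mol %), hydroquinone (10 mol %), 2 (1.1 equiv, freshly made cold 0.5 M solution), THF, 0 °C; cold NaHCO3 wash, used crude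
Reagents that add atoms: none
Why: Proposed new method: the E-enamine of 1 attacks the weak O–O bond of the diacyl peroxide (displacement at oxygen, isobutyrate leaving) from the face away from the trityl group, which sets C8 as (S) and installs the natural isobutyrate in one operation; the closest known reaction is the secondary-amine-catalysed α-benzoyloxylation of aldehydes with dibenzoyl peroxide, extended here to an aliphatic diacyl peroxide, with hydroquinone suppressing radical decomposition.

Step 2
Reactants: 3 (2S)-1-[(tert-butyldimethylsilyl)oxy]-3-oxopropan-2-yl 2-methylpropanoate; 4 1,1,1,3,3,3-hexafluoropropan-2-yl acrylate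
Product: 6 1,1,1,3,3,3-hexafluoropropan-2-yl (3S,4S)-3-acetoxy-5-[(tert-butyldimethylsilyl)oxy]-4-(isobutyryloxy)-2-methylenepentanoate, via Baylis–Hillman alcohol 5 (not isolated)
Conditions: β-isocupreidine (10 mol %), 4 (1.3 equiv), DMF, −55 °C, 60 h; cold 0.5 M HCl wash; then AcCl, pyridine, CH2Cl2, −20 to 0 °C
Reagents that add atoms: acetyl chloride, CC(Cl)=O
Why: Morita–Baylis–Hillman reaction under chiral Lewis-base control, in which the catalyst attacks its usual aldehyde face, the matched pairing for an (S)-α-heteroatom aldehyde (as with N-protected (S)-α-amino aldehydes), giving the 8,9-syn adduct with C9 (S); the amine is washed out before acylation so that it cannot transpose the allylic acetate.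

Step 3
Reactants: 6 hexafluoroisopropyl ester from step 2
Product: 7 methyl (3S,4S)-3-acetoxy-5-[(tert-butyldimethylsilyl)oxy]-4-(isobutyryloxy)-2-methylenepentanoate
Conditions: MeOH, iPr2NEt (0.5 equiv), 0 °C to rt
Reagents that add atoms: methanol, CO
Why: Transesterification of an activated ester: the hexafluoroisopropyl ester exchanges with methanol far faster than the secondary acetate and isobutyrate, and the non-nucleophilic base does not attack the allylic acetate; no stereocenter is touched.

Step 4
Reactants: 7 silyl ether from step 3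
Product: 8 methyl (3S,4S)-3-acetoxy-5-hydroxy-4-(isobutyryloxy)-2-methylenepentanoate
Conditions: HF·pyridine, pyridine, THF, 0 °C
Reagents that add atoms: none
Why: Fluoride desilylation under buffered, mildly acidic conditions frees the primary alcohol without base, so the neighbouring isobutyrate does not migrate.

Step 5
Reactants: 8 primary alcohol from step 4
Product: 9 methyl (3S,4R)-3-acetoxy-4-(isobutyryloxy)-2-methylene-5-oxopentanoate
Conditions: Dess–Martin periodinane, CH2Cl2, 0 °C; used at once
Reagents that add atoms: none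
Why: Dess–Martin oxidation is fast and non-basic, so the α-acyloxy aldehyde forms without epimerisation at C8 or β-elimination of the C9 acetate (the descriptor at C8 changes only because the CIP priorities change).

Step 6
Reactants: 9 aldehyde from step 5; 10 methyl 2-[bis(2,2,2-trifluoroethoxy)phosphoryl]-2-bromoacetate
Product: 11 dimethyl (2E,4S,5S)-5-acetoxy-2-bromo-4-(isobutyryloxy)-6-methylenehept-2-enedioate
Conditions: 10, KN(SiMe3)2, 18-crown-6, THF, −78 °C, then 9
Reagents that add atoms: none
Why: Horner–Wadsworth–Emmons olefination with a bis(trifluoroethyl) bromophosphonate (Still–Gennari-type kinetic control) places the ester cis to C8 and the bromine trans, the geometry that later dictates the trans lactone.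

Step 7
Reactants: 11 bromo-enoate from step 6; 12 2-(iodomethyl)-4,4,5,5-tetramethyl-1,3,2-dioxaborolane
Product: 13 dimethyl (2Z,4S,5S)-5-acetoxy-4-(isobutyryloxy)-6-methylene-2-[(4,4,5,5-tetramethyl-1,3,2-dioxaborolan-2-yl)methyl]hept-2-enedioate
Conditions: 12, Zn dust, THF, rt; then 11, Pd2(dba)3 (2.5 mol %), P(2-furyl)3 (10 mol %), THF, rt
Reagents that add atoms: none
Why: Negishi sp2–sp3 coupling with retention of alkene geometry gives the (Z)-2-(methoxycarbonyl)allylboronate; the weakly donating furylphosphine is chosen so that oxidative addition of zerovalent palladium into the activated alkenyl bromide outruns ionisation of the allylic acetate.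

Step 8
Reactants: 14 acrolein; 15 benzeneselenol
Product: 16 3-(phenylselanyl)propanal
Conditions: Et3N (1 mol %), CH2Cl2, 0 °C
Reagents that add atoms: none
Why: Conjugate (selena-Michael) addition gives a saturated acrolein surrogate whose masked C=C cannot compete as a dienophile in the next step.

Step 9
Reactants: 16 3-(phenylselanyl)propanal; 17 (E)-3-[(tert-butyldimethylsilyl)oxy]-N,N-dimethylbuta-1,3-dien-1-amine
Product: 19 (2S)-2-[2-(phenylselanyl)ethyl]-2,3-dihydro-4H-pyran-4-one, via aminal cycloadduct 18 (not isolated)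
Conditions: (4R,5R)-2,2-dimethyl-α,α,α′,α′-tetra(1-naphthyl)-1,3-dioxolane-4,5-dimethanol (20 mol %; the enantiomer is chosen for Si-face addition), toluene, −60 °C; then AcCl, CH2Cl2, −78 °C
Reagents that add atoms: none
Why: Hydrogen-bond-catalysed hetero-Diels–Alder reaction in which the chiral diol activates the aldehyde and shields one face so that the diene terminus adds to the Si face, setting C2 as (S); acetyl chloride then expels dimethylamine and the silyl group to unveil the dihydropyranone.

Step 10
Reactants: 19 selenide from step 9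
Product: 21 (2S)-2-ethenyl-2,3-dihydro-4H-pyran-4-one, via selenoxide 20 (not isolated)
Conditions: 30 % H2O2, pyridine, CH2Cl2, 0 °C to rt
Reagents that add atoms: none
Why: Oxidation to the selenoxide and its syn-elimination (the only β-hydrogens are on C1) give the vinyl group without touching C2.

Step 11
Reactants: 21 vinyl dihydropyranone from step 10; 22 tributyl{[(2-methoxypropan-2-yl)oxy]methyl}stannane
Product: 24 (6S)-6-ethenyl-4-(hydroxymethyl)-5,6-dihydro-2H-pyran-2-ol (anomer mixture), via tertiary alcohol adduct 23 (not isolated)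
Conditions: 22, n-BuLi, THF, −78 °C; then 21, −78 °C; then 0.1 M HCl, THF/H2O, 0 °C
Reagents that add atoms: water, O
Why: 1,2-Addition of the α-alkoxymethyllithium to the vinylogous ester carbonyl, then acid-mediated allylic transposition through the ring oxocarbenium ion (Stork–Danheiser/Ferrier type) with cleavage of the mixed acetal; C2–O and C6 stay tied in the six-membered ring, so C3 and C6 are necessarily cis on the new C4=C5 bond.

Step 12
Reactants: 13 (Z)-allylboronate from step 7; 24 lactol from step 11
Product: 26 seco α-methylene-γ-butyrolactone (2S,6R,7S,8S,9S; C1 as vinyl and C10 as acrylate methylene), via borate adduct 25 (not isolated)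
Conditions: toluene (0.2 M), 70 °C, 48 h; then p-TsOH·H2O (10 mol %), CH2Cl2, rt
Reagents that add atoms: none
Why: Thermal allylboration of the open hydroxy-enal form of 24 through a chair transition state, in which C8 trans to CH2B gives the 6,7-anti adduct (trans lactone) and the aldehyde approaches C7 anti to the bulky C9 branch with H-8 eclipsing the alkene (allylic 1,3-strain), setting C7 (S) and C6 (R); acid then closes the lactone with loss of methanol.

Step 13
Reactants: 26 seco-lactone from step 12
Product: 27 CNP0301018.3 (target)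
Conditions: second-generation Hoveyda–Grubbs catalyst RuCl2(H2IMes)(=CH-C6H4-2-OiPr) (2 × 10 mol %), 1,4-benzoquinone (20 mol %), toluene (1 mM), 80 °C
Reagents that add atoms: none
Why: Ring-closing metathesis in which the ruthenium carbene loads on the C1 vinyl group and closes onto the acrylate CH2 at C10 with loss of ethene, the ten-membered ring holding C2 and C9 cis on the new trisubstituted alkene (E by CIP); closure onto the lactone methylene would need a bridgehead alkene in an eight-membered ring and is disfavoured, and no stereocenter is touched.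

## Compound list

1 | 3-[(tert-butyldimethylsilyl)oxy]propanal | O=CCCO[Si](C)(C)C(C)(C)C | starting material
2 | bis(2-methylpropanoyl) peroxide (diisobutyryl peroxide) | CC(C)C(=O)OOC(=O)C(C)C | starting material
3 | (2S)-1-[(tert-butyldimethylsilyl)oxy]-3-oxopropan-2-yl 2-methylpropanoate | O=C[C@@H](OC(=O)C(C)C)CO[Si](C)(C)C(C)(C)C | intermediate
4 | 1,1,1,3,3,3-hexafluoropropan-2-yl acrylate | C=CC(=O)OC(C(F)(F)F)C(F)(F)F | starting material
5 | 1,1,1,3,3,3-hexafluoropropan-2-yl (3S,4S)-5-[(tert-butyldimethylsilyl)oxy]-3-hydroxy-4-(isobutyryloxy)-2-methylenepentanoate | C=C(C(=O)OC(C(F)(F)F)C(F)(F)F)[C@H](O)[C@@H](OC(=O)C(C)C)CO[Si](C)(C)C(C)(C)C | intermediate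
6 | 1,1,1,3,3,3-hexafluoropropan-2-yl (3S,4S)-3-acetoxy-5-[(tert-butyldimethylsilyl)oxy]-4-(isobutyryloxy)-2-methylenepentanoate | C=C(C(=O)OC(C(F)(F)F)C(F)(F)F)[C@H](OC(C)=O)[C@@H](OC(=O)C(C)C)CO[Si](C)(C)C(C)(C)C | intermediate
7 | methyl (3S,4S)-3-acetoxy-5-[(tert-butyldimethylsilyl)oxy]-4-(isobutyryloxy)-2-methylenepentanoate | C=C(C(=O)OC)[C@H](OC(C)=O)[C@@H](OC(=O)C(C)C)CO[Si](C)(C)C(C)(C)C | intermediate
8 | methyl (3S,4S)-3-acetoxy-5-hydroxy-4-(isobutyryloxy)-2-methylenepentanoate | C=C(C(=O)OC)[C@H](OC(C)=O)[C@@H](OC(=O)C(C)C)CO | intermediate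
9 | methyl (3S,4R)-3-acetoxy-4-(isobutyryloxy)-2-methylene-5-oxopentanoate | C=C(C(=O)OC)[C@H](OC(C)=O)[C@@H](OC(=O)C(C)C)C=O | intermediate
10 | methyl 2-[bis(2,2,2-trifluoroethoxy)phosphoryl]-2-bromoacetate (olefination reagent; its labile P–CHBr carbon plays no stereochemical role) | COC(=O)C(Br)P(=O)(OCC(F)(F)F)OCC(F)(F)F | starting material
11 | dimethyl (2E,4S,5S)-5-acetoxy-2-bromo-4-(isobutyryloxy)-6-methylenehept-2-enedioate | C=C(C(=O)OC)[C@H](OC(C)=O)[C@@H](OC(=O)C(C)C)/C=C(/Br)C(=O)OC | intermediate
12 | 2-(iodomethyl)-4,4,5,5-tetramethyl-1,3,2-dioxaborolane | ICB1OC(C)(C)C(C)(C)O1 | starting material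
13 | dimethyl (2Z,4S,5S)-5-acetoxy-4-(isobutyryloxy)-6-methylene-2-[(4,4,5,5-tetramethyl-1,3,2-dioxaborolan-2-yl)methyl]hept-2-enedioate | C=C(C(=O)OC)[C@H](OC(C)=O)[C@@H](OC(=O)C(C)C)/C=C(/CB1OC(C)(C)C(C)(C)O1)C(=O)OC | intermediate
14 | acrolein | C=CC=O | starting material
15 | benzeneselenol | [SeH]c1ccccc1 | starting material
16 | 3-(phenylselanyl)propanal | O=CCC[Se]c1ccccc1 | intermediate
17 | (E)-3-[(tert-butyldimethylsilyl)oxy]-N,N-dimethylbuta-1,3-dien-1-amine | CN(C)/C=C/C(=C)O[Si](C)(C)C(C)(C)C | starting material
18 | (6S)-4-[(tert-butyldimethylsilyl)oxy]-N,N-dimethyl-6-[2-(phenylselanyl)ethyl]-5,6-dihydro-2H-pyran-2-amine (aminal carbon unassigned) | CN(C)C1C=C(O[Si](C)(C)C(C)(C)C)C[C@@H](CC[Se]c2ccccc2)O1 | intermediate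
19 | (2S)-2-[2-(phenylselanyl)ethyl]-2,3-dihydro-4H-pyran-4-one | O=C1C=CO[C@H](CC[Se]c2ccccc2)C1 | intermediate
20 | (2S)-2-[2-(phenylseleninyl)ethyl]-2,3-dihydro-4H-pyran-4-one (selenoxide) | O=C1C=CO[C@H](CC[Se](=O)c2ccccc2)C1 | intermediate
21 | (2S)-2-ethenyl-2,3-dihydro-4H-pyran-4-one | O=C1C=CO[C@H](C=C)C1 | intermediate
22 | tributyl{[(2-methoxypropan-2-yl)oxy]methyl}stannane | CCCC[Sn](CCCC)(CCCC)COC(C)(C)OC | starting material
23 | (2S)-2-ethenyl-4-{[(2-methoxypropan-2-yl)oxy]methyl}-3,4-dihydro-2H-pyran-4-ol (C4 unassigned) | OC1(COC(C)(C)OC)C=CO[C@H](C=C)C1 | intermediate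
24 | (6S)-6-ethenyl-4-(hydroxymethyl)-5,6-dihydro-2H-pyran-2-ol (anomer mixture) | OCC1=CC(O)O[C@H](C=C)C1 | intermediate
25 | open-chain allylboration adduct (2S,6R,7S,8S,9S): C6–O–B(pinacolato) borate, C12 still a methyl ester, C11=C13 methylene | C=C(C(=O)OC)[C@@H]([C@H](OB1OC(C)(C)C(C)(C)O1)/C=C(/CO)C[C@H](O)C=C)[C@H](OC(=O)C(C)C)[C@@H](OC(C)=O)C(=C)C(=O)OC | intermediate
26 | seco-lactone: methyl (3S,4S)-3-acetoxy-4-{(2R,3S)-2-[(1E,4S)-4-hydroxy-2-(hydroxymethyl)hexa-1,5-dien-1-yl]-4-methylene-5-oxotetrahydrofuran-3-yl}-4-(isobutyryloxy)-2-methylenebutanoate | C=C1C(=O)O[C@H](/C=C(/CO)C[C@H](O)C=C)[C@H]1[C@H](OC(=O)C(C)C)[C@@H](OC(C)=O)C(=C)C(=O)OC | intermediate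
27 | CNP0301018.3: methyl (2S,6R,7S,8S,9S)-9-acetoxy-2,15-dihydroxy-8-(isobutyryloxy)germacra-1(10)E,4E,11(13)-trien-12,6-olid-14-oate (both ring alkenes cis within the ring) | C=C1C(=O)O[C@@H]2/C=C(/CO)C[C@H](O)/C=C(/C(=O)OC)[C@H](OC(C)=O)[C@@H](OC(=O)C(C)C)[C@@H]12 | target

## Step count and risks

Total: 13 steps. Longest linear sequence: 9 steps (steps 1–7, 12, 13); the west branch is steps 8–11.

**Step 13 (ring-closing metathesis).** The acrylate partner is a hindered, electron-poor 1,1-disubstituted alkene and the ring is ten-membered; oligomerisation or stalling are the likely failures. Fallback: invert the order of the two ring-forming events. Setting out from 13 and 24, cross-metathesis (same ruthenium catalyst, excess 24, 40 °C) joins C1 to C10 while both partners are unstrained. This gives the lactol-tethered allylboronate seco compound F4, whose ring-cis C1=C10 geometry would have to be secured by separation of the alkene isomers. Warming F4 at high dilution (toluene, 70 °C) closes the ten-membered ring by intramolecular allylboration, and p-TsOH then forms the lactone, coming back to the route at 27.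

**Step 1 (new α-isobutyryloxylation).** The aliphatic peroxide may oxidise the amine catalyst or decompose faster than it is attacked. Fallback with known chemistry, setting out from 1: D-proline-catalysed α-aminoxylation with nitrosobenzene and reduction in the same flask with NaBH4 give (2R)-2-(anilinooxy)-3-[(tert-butyldimethylsilyl)oxy]propan-1-ol F1. Hydrogenolysis of the N–O bond (H2, Pd/C, MeOH) gives (2R)-3-[(tert-butyldimethylsilyl)oxy]propane-1,2-diol F2. Trimethyl orthoisobutyrate with PPTS, then aqueous acetic acid, opens the cyclic orthoester to the secondary ester (2R)-1-[(tert-butyldimethylsilyl)oxy]-3-hydroxypropan-2-yl 2-methylpropanoate F3. Dess–Martin oxidation of F3 comes back to the route at 3.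

**Step 12 (allylboration/lactonisation).** The lactol may release its aldehyde too slowly for the deactivated boronate, and the facial selectivity at C7 rests on substrate control alone.

## Further compounds

F1 | step 1 | (2R)-2-(anilinooxy)-3-[(tert-butyldimethylsilyl)oxy]propan-1-ol | OC[C@@H](ONc1ccccc1)CO[Si](C)(C)C(C)(C)C
F2 | step 1 | (2R)-3-[(tert-butyldimethylsilyl)oxy]propane-1,2-diol | OC[C@@H](O)CO[Si](C)(C)C(C)(C)C
F3 | step 1 | (2R)-1-[(tert-butyldimethylsilyl)oxy]-3-hydroxypropan-2-yl 2-methylpropanoate | OC[C@@H](OC(=O)C(C)C)CO[Si](C)(C)C(C)(C)C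
F4 | step 13 | lactol-tethered allylboronate seco compound (C1=C10 formed with C2 trans to CO2Me; lactol and CH2B(pinacolato) still open) | OCC1=CC(O)O[C@H](/C=C(/C(=O)OC)[C@H](OC(C)=O)[C@@H](OC(=O)C(C)C)/C=C(/CB2OC(C)(C)C(C)(C)O2)C(=O)OC)C1
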